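**Retrosynthetic overview**
1. Target 19 ← phenol unmasking and C4 alcohol oxidation ← alkenylalane/benzyl chloride coupling of alkyne 11 with arene 15 (E-trisubstituted alkene from syn-carboalumination).
2. Alkyne 11 ← propargylation of hydrindanone 10, the C6 carbinol being set anti to the axial C7a methyl of a locked chair.
3. Hydrindanone 10 ← ozonolysis of cyclopentene 8 and proline aldol re-closure (C4–C5 bond) to the six-membered ring.
4. Cyclopentene 8 ← Wolff–Kishner ← B-alkyl Suzuki coupling of enol triflate 3 with the borane from 2-methylbut-3-en-2-ol.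
5. Triflate 3 ← enantiotopos-selective enolisation/triflation of the C2v-symmetric Weiss diketone 1. Ring order: the cyclopentane with both cis quaternary methyls is present from the start; the cyclohexanone is made second, from the other five-membered ring.

Assumption 1: the hydrindane locants of the target (C3a/C7a ring fusion, C4 carbonyl, C5, C6 carbinol, C7) are used for all hydrindane intermediates.
Assumption 2: one enantiomer of the amide is taken to remove the proton that leads to 3 as drawn (by analogy with cis-bicyclo[3.3.0]octan-3-ones); that enantiomer is identified by a test reaction.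

**Step 1**
Reactants: 1 cis-1,5-dimethylbicyclo[3.3.0]octane-3,7-dione (meso)
Product: 3 (1S,5S)-1,5-dimethyl-7-oxobicyclo[3.3.0]oct-2-en-3-yl trifluoromethanesulfonate, via lithium enolate 2 (not isolated)
Conditions: C2-symmetric bis(1-phenylethyl)amine (1.05 equiv, enantiomer chosen for the configuration of 3), n-BuLi, LiCl, THF, −100 °C; Comins' reagent, −78 → 0 °C; NH4Cl work-up
Reagents that add atoms: Comins' reagent, N-(5-chloropyridin-2-yl)-N-(trifluoromethylsulfonyl)trifluoromethanesulfonamide, FC(F)(F)S(=O)(=O)N(c1ccc(Cl)cn1)S(=O)(=O)C(F)(F)F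
Why: Enantiotopos-selective deprotonation by a homochiral lithium amide (Simpkins–Koga desymmetrisation, precedented on the mono-ketal of the parent dione) followed by O-triflation gives one chiral mono-enolate from the four symmetry-related α-CH2 groups, so one operation fixes the absolute configuration of both quaternary carbons and tells the two carbonyls apart.

**Step 2**
Reactants: 3 (1S,5S)-1,5-dimethyl-7-oxobicyclo[3.3.0]oct-2-en-3-yl trifluoromethanesulfonate; 4 2-methylbut-3-en-2-ol
Product: 6 (1S,5S)-3-(3-hydroxy-3-methylbutyl)-1,5-dimethylbicyclo[3.3.0]oct-2-en-7-one, via alkylborane 5 (not isolated)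
Conditions: 4, 9-BBN-H, THF, 0 °C → rt; then 3, PdCl2(dppf) (5 mol%), 3 M aq K3PO4, DMF/THF, 50 °C
Reagents that add atoms: none
Why: B-alkyl Suzuki–Miyaura coupling, in which anti-Markovnikov hydroboration gives a primary alkylborane that couples with the enol triflate without touching the ketone, the free tertiary alcohol or any stereocentre.

**Step 3**
Reactants: 6 (1S,5S)-3-(3-hydroxy-3-methylbutyl)-1,5-dimethylbicyclo[3.3.0]oct-2-en-7-one
Product: 8 4-[(1S,5R)-1,5-dimethylbicyclo[3.3.0]oct-2-en-3-yl]-2-methylbutan-2-ol, via hydrazone 7 (not isolated)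
Conditions: N2H4·H2O, KOH, diethylene glycol, 130 °C then 200 °C
Reagents that add atoms: none
Why: Wolff–Kishner (Huang-Minlon) reduction removes the remaining cyclopentanone carbonyl, while the isolated trisubstituted alkene, the tertiary alcohol and the non-epimerisable quaternary centres survive hot alkali.

**Step 4**
Reactants: 8 4-[(1S,5R)-1,5-dimethylbicyclo[3.3.0]oct-2-en-3-yl]-2-methylbutan-2-ol
Product: 10 (3aR,4S,5S,7aR)-4-hydroxy-5-(2-hydroxy-2-methylpropyl)-3a,7a-dimethyloctahydro-6H-inden-6-one, via keto aldehyde 9 (not isolated)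
Conditions: O3, CH2Cl2/MeOH, −78 °C; Me2S, → rt; concentrate; (S)-proline (30 mol%), DMSO, rt; Et3N wash
Reagents that add atoms: ozone, O=[O+][O-]
Why: Ozonolysis opens the cyclopentene to a 1,5-keto aldehyde whose aldehyde cannot enolise, and a proline enamine 6-enolendo aldol (Hajos–Parrish type, Houk–List transition state) closes the six-membered ring with the C4 hydroxyl anti to the angular methyls under catalyst control (the substrate itself has almost no facial bias), after which C5 settles in the all-equatorial trans arrangement.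

**Step 5**
Reactants: 10 (3aR,4S,5S,7aR)-4-hydroxy-5-(2-hydroxy-2-methylpropyl)-3a,7a-dimethyloctahydro-6H-inden-6-one
Product: 11 (3aR,4S,5S,6R,7aR)-5-(2-hydroxy-2-methylpropyl)-3a,7a-dimethyl-6-(prop-2-yn-1-yl)octahydro-1H-indene-4,6-diol
Conditions: propargyl bromide (3 equiv), Zn dust, THF/sat. aq NH4Cl, 0 °C → rt
Reagents that add atoms: propargyl bromide, C#CCBr
Why: Barbier propargylation, in which the equatorial C4-OH and C5 side chain lock the chair that carries the C7a methyl axial, so the allenylzinc attacks the C6 carbonyl equatorially, anti to that 1,3-diaxial methyl (the 3,3,5-trimethylcyclohexanone pattern), giving the axial tertiary alcohol cis to the C5 side chain.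

**Step 6**
Reactants: 12 2-methylhydroquinone
Product: 13 4-methoxy-2-methylphenol
Conditions: MeOH, H2SO4, NaNO2 (10 mol%), rt
Reagents that add atoms: methanol, CO
Why: Nitrite-initiated acid-catalysed mono-etherification of a hydroquinone (through the quinone hemiketal), which takes place at the hydroxyl remote from the ring methyl.

**Step 7**
Reactants: 13 4-methoxy-2-methylphenol
Product: 14 2-[(dimethylamino)methyl]-4-methoxy-6-methylphenol
Conditions: 40% aq Me2NH, 37% aq CH2O, EtOH, reflux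
Reagents that add atoms: formaldehyde, C=O; dimethylamine, CNC
Why: Phenol Mannich reaction, with aminomethylation at the only free position ortho to the hydroxyl.

**Step 8**
Reactants: 14 2-[(dimethylamino)methyl]-4-methoxy-6-methylphenol
Product: 15 2-(chloromethyl)-4-methoxy-6-methylphenyl ethyl carbonate
Conditions: ClCO2Et (2.5 equiv), K2CO3 (1.1 equiv), CH2Cl2, 0 → 40 °C
Reagents that add atoms: ethyl chloroformate, CCOC(=O)Cl
Why: The chloroformate both O-acylates the phenol and effects a von Braun-type N-acylation/debenzylation, chloride displacing the acylammonium group at the benzylic carbon.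

**Step 9**
Reactants: 11 (3aR,4S,5S,6R,7aR)-5-(2-hydroxy-2-methylpropyl)-3a,7a-dimethyl-6-(prop-2-yn-1-yl)octahydro-1H-indene-4,6-diol; 15 2-(chloromethyl)-4-methoxy-6-methylphenyl ethyl carbonate
Product: 17 ethyl 2-{(2E)-4-[(3aR,4S,5S,6R,7aR)-4,6-dihydroxy-5-(2-hydroxy-2-methylpropyl)-3a,7a-dimethyloctahydro-1H-inden-6-yl]-3-methylbut-2-en-1-yl}-4-methoxy-6-methylphenyl carbonate, via alkenylalane 16 (not isolated)
Conditions: AlMe3 (6 equiv), Cp2ZrCl2 (0.5 equiv), CH2Cl2, 0 °C → rt; volatiles removed; 15, Pd(PPh3)4 (5 mol%), THF, rt; Rochelle-salt work-up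
Reagents that add atoms: trimethylaluminium, C[Al](C)C
Why: Negishi zirconium-catalysed syn-carboalumination of the terminal alkyne (the three hydroxyls ride through as aluminium alkoxides) gives the (E)-2-methylalkenylalane, which couples with the benzylic chloride at zerovalent palladium with retention and so fixes the E trisubstituted alkene.

**Step 10**
Reactants: 17 ethyl 2-{(2E)-4-[(3aR,4S,5S,6R,7aR)-4,6-dihydroxy-5-(2-hydroxy-2-methylpropyl)-3a,7a-dimethyloctahydro-1H-inden-6-yl]-3-methylbut-2-en-1-yl}-4-methoxy-6-methylphenyl carbonate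
Product: 18 ethyl 2-{(2E)-4-[(3aR,5R,6R,7aR)-6-hydroxy-5-(2-hydroxy-2-methylpropyl)-3a,7a-dimethyl-4-oxooctahydro-1H-inden-6-yl]-3-methylbut-2-en-1-yl}-4-methoxy-6-methylphenyl carbonate
Conditions: Dess–Martin periodinane (1.5 equiv), NaHCO3, CH2Cl2, 0 °C → rt
Reagents that add atoms: none
Why: Dess–Martin oxidation of the only secondary alcohol leaves the two tertiary alcohols, the alkene and the carbonate alone, and C5, now α to the ketone, stays in the trans-diequatorial arrangement that the target requires.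

**Step 11**
Reactants: 18 ethyl 2-{(2E)-4-[(3aR,5R,6R,7aR)-6-hydroxy-5-(2-hydroxy-2-methylpropyl)-3a,7a-dimethyl-4-oxooctahydro-1H-inden-6-yl]-3-methylbut-2-en-1-yl}-4-methoxy-6-methylphenyl carbonate
Product: 19 (3aR,5R,6R,7aR)-6-hydroxy-6-[(2E)-4-(2-hydroxy-5-methoxy-3-methylphenyl)-2-methylbut-2-en-1-yl]-5-(2-hydroxy-2-methylpropyl)-3a,7a-dimethyloctahydro-4H-inden-4-one
Conditions: pyrrolidine (3 equiv), MeCN, rt
Reagents that add atoms: none
Why: Aminolysis of the activated aryl carbonate frees the phenol under conditions too mild for retro-aldol cleavage of the β-hydroxy ketone.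

**Compound list**
1 | cis-1,5-dimethylbicyclo[3.3.0]octane-3,7-dione (meso) | O=C1C[C@@]2(C)CC(=O)C[C@@]2(C)C1 | starting material
2 | lithium enolate of 1 | C1(O[Li])C[C@@]2(C)CC(=O)C[C@@]2(C)C=1 | intermediate
3 | (1S,5S)-1,5-dimethyl-7-oxobicyclo[3.3.0]oct-2-en-3-yl trifluoromethanesulfonate | C1(OS(=O)(=O)C(F)(F)F)C[C@@]2(C)CC(=O)C[C@@]2(C)C=1 | intermediate
4 | 2-methylbut-3-en-2-ol | CC(C)(O)C=C | starting material
5 | B-(3-hydroxy-3-methylbutyl)-9-borabicyclo[3.3.1]nonane | CC(C)(O)CCB1C2CCCC1CCC2 | intermediate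
6 | (1S,5S)-3-(3-hydroxy-3-methylbutyl)-1,5-dimethylbicyclo[3.3.0]oct-2-en-7-one | C1(CCC(C)(C)O)C[C@@]2(C)CC(=O)C[C@@]2(C)C=1 | intermediate
7 | hydrazone of 6 | C1(CCC(C)(C)O)C[C@@]2(C)CC(=NN)C[C@@]2(C)C=1 | intermediate
8 | 4-[(1S,5R)-1,5-dimethylbicyclo[3.3.0]oct-2-en-3-yl]-2-methylbutan-2-ol | C1(CCC(C)(C)O)C[C@@]2(C)CCC[C@@]2(C)C=1 | intermediate
9 | (1R,2R)-2-(5-hydroxy-5-methyl-2-oxohexyl)-1,2-dimethylcyclopentane-1-carbaldehyde | CC(C)(O)CCC(=O)C[C@@]1(C)CCC[C@@]1(C)C=O | intermediate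
10 | (3aR,4S,5S,7aR)-4-hydroxy-5-(2-hydroxy-2-methylpropyl)-3a,7a-dimethyloctahydro-6H-inden-6-one (target numbering) | O=C1C[C@@]2(C)CCC[C@@]2(C)[C@@H](O)[C@@H]1CC(C)(C)O | intermediate
11 | (3aR,4S,5S,6R,7aR)-5-(2-hydroxy-2-methylpropyl)-3a,7a-dimethyl-6-(prop-2-yn-1-yl)octahydro-1H-indene-4,6-diol | C#CC[C@@]1(O)C[C@@]2(C)CCC[C@@]2(C)[C@@H](O)[C@@H]1CC(C)(C)O | intermediate
12 | 2-methylhydroquinone | Cc1cc(O)ccc1O | starting material
13 | 4-methoxy-2-methylphenol | COc1ccc(O)c(C)c1 | intermediate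
14 | 2-[(dimethylamino)methyl]-4-methoxy-6-methylphenol | CN(C)Cc1cc(OC)cc(C)c1O | intermediate
15 | 2-(chloromethyl)-4-methoxy-6-methylphenyl ethyl carbonate | CCOC(=O)Oc1c(C)cc(OC)cc1CCl | intermediate
16 | (E)-alkenyl(dimethyl)alane from 11 (hydroxyls present as aluminium alkoxides) | C[Al](C)/C=C(\C)C[C@@]1(O)C[C@@]2(C)CCC[C@@]2(C)[C@@H](O)[C@@H]1CC(C)(C)O | intermediate
17 | ethyl 2-{(2E)-4-[(3aR,4S,5S,6R,7aR)-4,6-dihydroxy-5-(2-hydroxy-2-methylpropyl)-3a,7a-dimethyloctahydro-1H-inden-6-yl]-3-methylbut-2-en-1-yl}-4-methoxy-6-methylphenyl carbonate | CCOC(=O)Oc1c(C)cc(OC)cc1C/C=C(\C)C[C@@]2(O)C[C@@]3(C)CCC[C@@]3(C)[C@@H](O)[C@@H]2CC(C)(C)O | intermediate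
18 | ethyl 2-{(2E)-4-[(3aR,5R,6R,7aR)-6-hydroxy-5-(2-hydroxy-2-methylpropyl)-3a,7a-dimethyl-4-oxooctahydro-1H-inden-6-yl]-3-methylbut-2-en-1-yl}-4-methoxy-6-methylphenyl carbonate | CCOC(=O)Oc1c(C)cc(OC)cc1C/C=C(\C)C[C@@]2(O)C[C@@]3(C)CCC[C@@]3(C)C(=O)[C@@H]2CC(C)(C)O | intermediate
19 | (3aR,5R,6R,7aR)-6-hydroxy-6-[(2E)-4-(2-hydroxy-5-methoxy-3-methylphenyl)-2-methylbut-2-en-1-yl]-5-(2-hydroxy-2-methylpropyl)-3a,7a-dimethyloctahydro-4H-inden-4-one | COc1cc(C)c(O)c(C/C=C(\C)C[C@@]2(O)C[C@@]3(C)CCC[C@@]3(C)C(=O)[C@@H]2CC(C)(C)O)c1 | target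

**Totals**
Total step count: 11. Longest linear sequence: 8 (steps 1–5 and 9–11; steps 6–8 make the arene partner).

**Steps most likely to fail**

Step 1 (mono- versus bis-enolisation of the diketone, and the level of enantioselection). The fallback sets out from 1 and comes back to the route at 8. Diketone 1 is mono-ketalised with 2,2-dimethylpropane-1,3-diol (TsOH, benzene) to the mono-ketal of cis-1,5-dimethylbicyclo[3.3.0]octane-3,7-dione F1. Wolff–Kishner reduction gives the ketal of cis-1,5-dimethylbicyclo[3.3.0]octan-3-one F2, and aqueous HCl frees the meso ketone cis-1,5-dimethylbicyclo[3.3.0]octan-3-one F3. This ketone has only one carbonyl and is deprotonated by the same chiral amide (of the enantiomeric series that leads to F4) with Me3SiCl present as internal quench, giving (1S,5R)-1,5-dimethyl-3-(trimethylsilyloxy)bicyclo[3.3.0]oct-2-ene F4. MeLi then Comins' reagent converts it into (1S,5R)-1,5-dimethylbicyclo[3.3.0]oct-2-en-3-yl trifluoromethanesulfonate F5, which undergoes the B-alkyl Suzuki coupling with borane 5 to give 8 directly.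

Step 4 (sense and level of the proline-controlled aldol, on which C5 and then C6 depend). The fallback sets out from 8 and comes back at 10. Ozonolysis of 8 (through 9) followed by piperidinium acetate gives the aldol-condensation product (3aS,7aR)-5-(2-hydroxy-2-methylpropyl)-3a,7a-dimethyl-1,2,3,3a,7,7a-hexahydro-6H-inden-6-one F6. Ligand-controlled copper-catalysed conjugate borylation (CuCl, NaOtBu, a homochiral ferrocenyl bisphosphine, B2pin2, MeOH) places boron on C4 anti to the angular methyls to give the 4-(pinacolboryl) ketone F7. NaBO3 oxidation with retention then gives 10.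

Step 9 (carboalumination of a tris-alkoxide and a one-pot aluminium-to-palladium coupling next to an aryl carbonate). The fallback sets out from 11 and 15 and comes back at 17. The carboalumination of 11 is quenched with I2 and the product is isolated as the (E)-vinyl iodide (3aR,4S,5S,6S,7aR)-6-[(2E)-3-iodo-2-methylprop-2-en-1-yl]-5-(2-hydroxy-2-methylpropyl)-3a,7a-dimethyloctahydro-1H-indene-4,6-diol F8. Chloride 15 is turned with Zn dust and LiCl into [2-(ethoxycarbonyloxy)-5-methoxy-3-methylbenzyl]zinc chloride F9. A Negishi coupling with reversed polarity (Pd(OAc)2, SPhos, THF) joins the two to 17.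

**Further compounds**
F1 | step 1 | cis-1,5-dimethylbicyclo[3.3.0]octane-3,7-dione mono(2,2-dimethylpropane-1,3-diyl) ketal | O=C1C[C@@]2(C)CC3(OCC(C)(C)CO3)C[C@@]2(C)C1
F2 | step 1 | cis-1,5-dimethylbicyclo[3.3.0]octan-3-one 2,2-dimethylpropane-1,3-diyl ketal | C1C[C@@]2(C)CC3(OCC(C)(C)CO3)C[C@@]2(C)C1
F3 | step 1 | cis-1,5-dimethylbicyclo[3.3.0]octan-3-one (meso) | O=C1C[C@@]2(C)CCC[C@@]2(C)C1
F4 | step 1 | (1S,5R)-1,5-dimethyl-3-(trimethylsilyloxy)bicyclo[3.3.0]oct-2-ene | C1(O[Si](C)(C)C)C[C@@]2(C)CCC[C@@]2(C)C=1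
F5 | step 1 | (1S,5R)-1,5-dimethylbicyclo[3.3.0]oct-2-en-3-yl trifluoromethanesulfonate | C1(OS(=O)(=O)C(F)(F)F)C[C@@]2(C)CCC[C@@]2(C)C=1
F6 | step 4 | (3aS,7aR)-5-(2-hydroxy-2-methylpropyl)-3a,7a-dimethyl-1,2,3,3a,7,7a-hexahydro-6H-inden-6-one | O=C1C[C@@]2(C)CCC[C@@]2(C)C=C1CC(C)(C)O
F7 | step 4 | (3aS,4S,5S,7aR)-5-(2-hydroxy-2-methylpropyl)-3a,7a-dimethyl-4-(4,4,5,5-tetramethyl-1,3,2-dioxaborolan-2-yl)octahydro-6H-inden-6-one | O=C1C[C@@]2(C)CCC[C@@]2(C)[C@@H](B3OC(C)(C)C(C)(C)O3)[C@@H]1CC(C)(C)O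
F8 | step 9 | (3aR,4S,5S,6S,7aR)-6-[(2E)-3-iodo-2-methylprop-2-en-1-yl]-5-(2-hydroxy-2-methylpropyl)-3a,7a-dimethyloctahydro-1H-indene-4,6-diol | I/C=C(\C)C[C@@]1(O)C[C@@]2(C)CCC[C@@]2(C)[C@@H](O)[C@@H]1CC(C)(C)O
F9 | step 9 | [2-(ethoxycarbonyloxy)-5-methoxy-3-methylbenzyl]zinc chloride | CCOC(=O)Oc1c(C)cc(OC)cc1C[Zn]Cl
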